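Assumption: (R)- and (S)-1,2-epoxypentane are both purchased in ≥98% ee.

## Retrosynthetic overview

1. Target 28 ⇒ global desilylation of 27; the ester C–O bond is cut by a late Mitsunobu esterification (inversion) into salicylic acid 16 and (S)-alcohol 26, two halves of similar size.
2. Each half ⇒ B-alkyl Suzuki–Miyaura coupling of an aryl triflate (5 or 20) with a terminal alkenol, made by CuI-catalysed opening of (R)- or (S)-1,2-epoxypentane with an ω-alkenyl Grignard reagent.
3. Both triflates ⇒ resorcinol, through meta-selective iridium-catalysed C–H borylation/oxidation of its bis-ether (this creates the 1,3,5-pattern).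
4. The carboxyl group of 16 ⇒ ring bromination, Li–Br exchange/CO2, then chelation-controlled mono-demethylation.
5. No ring is constructed: both benzene rings come ready-made from resorcinol.

## Route

**Acid half (fragment A)**

Step 1
Reactants: 1 resorcinol
Product: 2 1,3-dimethoxybenzene
Conditions: MeI (2.5 equiv), K2CO3, acetone, reflux
Reagents that add atoms: iodomethane, CI
Why: Williamson ether synthesis; both phenoxides are methylated by SN2 on MeI.

Step 2
Reactants: 2 1,3-dimethoxybenzene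
Product: 4 3,5-dimethoxyphenol, via pinacol arylboronate 3 (not isolated)
Conditions: [Ir(OMe)(cod)]2 (1.5 mol %), dtbpy (3 mol %), B2pin2 (0.6 equiv), THF, 80 °C; evaporate; then KHSO5 (as 2KHSO5·KHSO4·K2SO4), acetone/H2O, rt
Reagents that add atoms: bis(pinacolato)diboron, CC1(C)OB(OC1(C)C)B1OC(C)(C)C(C)(C)O1 (its boron sits only in 3); potassium peroxymonosulfate, [K+].[O-]S(=O)(=O)OO (gives the phenol oxygen)
Why: Sterically controlled iridium-catalysed C–H borylation hits the only C–H without an ortho substituent (C5), and peroxide oxidation of the C–B bond (1,2-aryl shift) gives the phenol in the same pot.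

Step 3
Reactants: 4 3,5-dimethoxyphenol
Product: 5 3,5-dimethoxyphenyl trifluoromethanesulfonate
Conditions: Tf2O, pyridine, CH2Cl2, 0 °C
Reagents that add atoms: trifluoromethanesulfonic anhydride, O=S(=O)(OS(=O)(=O)C(F)(F)F)C(F)(F)F
Why: O-sulfonylation of the phenol turns it into a cross-coupling electrophile.

Step 4
Reactants: 6 7-bromohept-1-ene, 7 (R)-1,2-epoxypentane
Product: 9 (R)-dodec-11-en-4-ol, via Grignard reagent 8 (not isolated)
Conditions: Mg, THF, rt; then 7, CuI (10 mol %), THF, −30 → 0 °C; aq NH4Cl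
Reagents that add atoms: magnesium, [Mg] (sits only in 8)
Why: Copper-catalysed Grignard opening of the epoxide by SN2 at the unsubstituted carbon; the C–O bond of the stereocenter is untouched, so the R configuration of 7 is carried over.

Step 5
Reactants: 9 (R)-dodec-11-en-4-ol
Product: 10 (R)-tert-butyl(dodec-11-en-4-yloxy)diphenylsilane
Conditions: TBDPSCl, imidazole, DMAP (cat.), DMF, rt → 40 °C
Reagents that add atoms: tert-butyl(chloro)diphenylsilane, CC(C)(C)[Si](Cl)(c1ccccc1)c1ccccc1
Why: Silylation of the secondary alcohol with the most acid- and Lewis-acid-stable common silyl group, needed for steps 7–9 and 15.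

Step 6
Reactants: 10 (R)-tert-butyl(dodec-11-en-4-yloxy)diphenylsilane, 5 3,5-dimethoxyphenyl trifluoromethanesulfonate
Product: 12 (R)-tert-butyl{[12-(3,5-dimethoxyphenyl)dodecan-4-yl]oxy}diphenylsilane, via alkyl-9-BBN 11 (not isolated)
Conditions: 9-BBN (1.3 equiv), THF, 0 °C → rt; then 5, PdCl2(dppf) (5 mol %), K3PO4·H2O, THF, 65 °C
Reagents that add atoms: 9-borabicyclo[3.3.1]nonane, [H]B1C2CCCC1CCC2 (its boron sits only in 11)
Why: Anti-Markovnikov hydroboration of the terminal alkene followed by B-alkyl Suzuki–Miyaura coupling (oxidative addition of the triflate to zerovalent palladium, base-assisted alkyl transfer) forms the aryl–CH2 bond.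

Step 7
Reactants: 12 (R)-tert-butyl{[12-(3,5-dimethoxyphenyl)dodecan-4-yl]oxy}diphenylsilane
Product: 13 (R)-{[12-(2-bromo-3,5-dimethoxyphenyl)dodecan-4-yl]oxy}(tert-butyl)diphenylsilane
Conditions: NBS (1.0 equiv), MeCN, 0 °C, dark
Reagents that add atoms: N-bromosuccinimide, O=C1CCC(=O)N1Br
Why: Electrophilic aromatic bromination goes para to one methoxy group and ortho to the alkyl chain, since the position between the two methoxy groups is more hindered.

Step 8
Reactants: 13 (R)-{[12-(2-bromo-3,5-dimethoxyphenyl)dodecan-4-yl]oxy}(tert-butyl)diphenylsilane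
Product: 15 2-[(9R)-9-(tert-butyldiphenylsilyloxy)dodecyl]-4,6-dimethoxybenzoic acid, via aryllithium 14 (not isolated)
Conditions: n-BuLi (1.1 equiv), THF, −78 °C; CO2 (g), −78 °C → rt; 1 M HCl
Reagents that add atoms: n-butyllithium, [Li]CCCC (its lithium sits only in 14); carbon dioxide, O=C=O
Why: Fast lithium–bromine exchange followed by carboxylation of the aryllithium puts the carboxyl group exactly where the bromine was.

Step 9
Reactants: 15 2-[(9R)-9-(tert-butyldiphenylsilyloxy)dodecyl]-4,6-dimethoxybenzoic acid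
Product: 16 2-[(9R)-9-(tert-butyldiphenylsilyloxy)dodecyl]-6-hydroxy-4-methoxybenzoic acid
Conditions: BCl3 (2.5 equiv), CH2Cl2, −78 → 0 °C; H2O
Reagents that add atoms: none
Why: Chelation-controlled Lewis-acid ether cleavage: boron bound to the carboxyl oxygen removes only the ortho methyl ether through a six-membered chelate, leaving the para methoxy group and the silyl ether.

**Alcohol half (fragment B)**

Step 10
Reactants: 1 resorcinol
Product: 17 1,3-bis(triisopropylsilyloxy)benzene
Conditions: TIPSCl (2.3 equiv), imidazole, DMF, rt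
Reagents that add atoms: chlorotriisopropylsilane, CC(C)[Si](Cl)(C(C)C)C(C)C
Why: Silylation of both phenols gives base-tolerant, fluoride-labile aryl ethers with no extra arene C–H bonds that could compete in the next step.

Step 11
Reactants: 17 1,3-bis(triisopropylsilyloxy)benzene
Product: 19 3,5-bis(triisopropylsilyloxy)phenol, via pinacol arylboronate 18 (not isolated)
Conditions: [Ir(OMe)(cod)]2 (1.5 mol %), dtbpy (3 mol %), B2pin2 (0.6 equiv), THF, 80 °C; evaporate; then KHSO5 (as 2KHSO5·KHSO4·K2SO4), acetone/H2O, rt, 10 min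
Reagents that add atoms: bis(pinacolato)diboron, CC1(C)OB(OC1(C)C)B1OC(C)(C)C(C)(C)O1 (its boron sits only in 18); potassium peroxymonosulfate, [K+].[O-]S(=O)(=O)OO (gives the phenol oxygen)
Why: Iridium-catalysed C–H borylation is steered to C5 because every other ring C–H is ortho to a bulky silyloxy group, and brief peroxide oxidation converts C–B into C–OH.

Step 12
Reactants: 19 3,5-bis(triisopropylsilyloxy)phenol
Product: 20 3,5-bis(triisopropylsilyloxy)phenyl trifluoromethanesulfonate
Conditions: Tf2O, pyridine, CH2Cl2, 0 °C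
Reagents that add atoms: trifluoromethanesulfonic anhydride, O=S(=O)(OS(=O)(=O)C(F)(F)F)C(F)(F)F
Why: O-sulfonylation of the free phenol under buffered conditions that leave the aryl silyl ethers intact.

Step 13
Reactants: 21 6-bromohex-1-ene, 22 (S)-1,2-epoxypentane
Product: 24 (S)-undec-10-en-4-ol, via Grignard reagent 23 (not isolated)
Conditions: Mg, THF, 0 °C → rt; then 22, CuI (10 mol %), THF, −30 → 0 °C; aq NH4Cl
Reagents that add atoms: magnesium, [Mg] (sits only in 23)
Why: Copper-catalysed Grignard opening of the epoxide at its CH2 terminus leaves the stereocenter untouched (S from 22); the Grignard reagent is made at or below rt to keep radical 5-exo cyclisation to a few percent, and that alkene-free isomer cannot react in step 14.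

Step 14
Reactants: 24 (S)-undec-10-en-4-ol, 20 3,5-bis(triisopropylsilyloxy)phenyl trifluoromethanesulfonate
Product: 26 (S)-11-[3,5-bis(triisopropylsilyloxy)phenyl]undecan-4-ol, via bis-9-BBN adduct 25 (not isolated)
Conditions: 9-BBN (2.3 equiv), THF, rt; then 20, PdCl2(dppf) (5 mol %), K3PO4·H2O, THF, 65 °C
Reagents that add atoms: 9-borabicyclo[3.3.1]nonane, [H]B1C2CCCC1CCC2 (its boron sits only in 25)
Why: Hydroboration/B-alkyl Suzuki–Miyaura coupling; the free hydroxyl uses one equivalent of 9-BBN as a borinate that is hydrolysed again on work-up, and the stereocenter is remote from the reacting sites.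

**Union and end game**

Step 15
Reactants: 16 2-[(9R)-9-(tert-butyldiphenylsilyloxy)dodecyl]-6-hydroxy-4-methoxybenzoic acid, 26 (S)-11-[3,5-bis(triisopropylsilyloxy)phenyl]undecan-4-ol
Product: 27 (R)-11-[3,5-bis(triisopropylsilyloxy)phenyl]undecan-4-yl 2-[(9R)-9-(tert-butyldiphenylsilyloxy)dodecyl]-6-hydroxy-4-methoxybenzoate
Conditions: PPh3 (1.5 equiv), DIAD (1.5 equiv), toluene, 0 °C → rt
Reagents that add atoms: none
Why: Mitsunobu esterification: the hydrogen-bonded, acidic salicylic acid attacks the alkoxyphosphonium ion by SN2 at carbon, which avoids attack at the hindered carbonyl and inverts the carbinol from S to the required R.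

Step 16
Reactants: 27 (R)-11-[3,5-bis(triisopropylsilyloxy)phenyl]undecan-4-yl 2-[(9R)-9-(tert-butyldiphenylsilyloxy)dodecyl]-6-hydroxy-4-methoxybenzoate
Product: 28 5'-methoxy-integracin B
Conditions: Bu4NF/AcOH (1:1, 8 equiv), THF, rt → 45 °C
Reagents that add atoms: none
Why: Buffered fluoride desilylation removes the two aryl silyl ethers and the secondary silyl ether in one operation, without touching the hindered ester, the methyl ether or either stereocenter.

## Compound list

1 | resorcinol (benzene-1,3-diol) | Oc1cccc(O)c1 | starting material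
2 | 1,3-dimethoxybenzene | COc1cccc(OC)c1 | intermediate
3 | 2-(3,5-dimethoxyphenyl)-4,4,5,5-tetramethyl-1,3,2-dioxaborolane | COc1cc(OC)cc(B2OC(C)(C)C(C)(C)O2)c1 | intermediate (not isolated)
4 | 3,5-dimethoxyphenol | COc1cc(O)cc(OC)c1 | intermediate
5 | 3,5-dimethoxyphenyl trifluoromethanesulfonate | COc1cc(OC)cc(OS(=O)(=O)C(F)(F)F)c1 | intermediate
6 | 7-bromohept-1-ene | C=CCCCCCBr | starting material
7 | (R)-1,2-epoxypentane [(2R)-2-propyloxirane] | CCC[C@@H]1CO1 | starting material
8 | hept-6-enylmagnesium bromide | C=CCCCCC[Mg]Br | intermediate (not isolated)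
9 | (R)-dodec-11-en-4-ol | CCC[C@@H](O)CCCCCCC=C | intermediate
10 | (R)-tert-butyl(dodec-11-en-4-yloxy)diphenylsilane | CCC[C@@H](O[Si](c1ccccc1)(c1ccccc1)C(C)(C)C)CCCCCCC=C | intermediate
11 | 9-[(9R)-9-(tert-butyldiphenylsilyloxy)dodecyl]-9-borabicyclo[3.3.1]nonane | CCC[C@@H](O[Si](c1ccccc1)(c1ccccc1)C(C)(C)C)CCCCCCCCB1C2CCCC1CCC2 | intermediate (not isolated)
12 | (R)-tert-butyl{[12-(3,5-dimethoxyphenyl)dodecan-4-yl]oxy}diphenylsilane | CCC[C@@H](O[Si](c1ccccc1)(c1ccccc1)C(C)(C)C)CCCCCCCCc1cc(OC)cc(OC)c1 | intermediate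
13 | (R)-{[12-(2-bromo-3,5-dimethoxyphenyl)dodecan-4-yl]oxy}(tert-butyl)diphenylsilane | CCC[C@@H](O[Si](c1ccccc1)(c1ccccc1)C(C)(C)C)CCCCCCCCc1cc(OC)cc(OC)c1Br | intermediate
14 | {2-[(9R)-9-(tert-butyldiphenylsilyloxy)dodecyl]-4,6-dimethoxyphenyl}lithium | CCC[C@@H](O[Si](c1ccccc1)(c1ccccc1)C(C)(C)C)CCCCCCCCc1cc(OC)cc(OC)c1[Li] | intermediate (not isolated)
15 | 2-[(9R)-9-(tert-butyldiphenylsilyloxy)dodecyl]-4,6-dimethoxybenzoic acid | CCC[C@@H](O[Si](c1ccccc1)(c1ccccc1)C(C)(C)C)CCCCCCCCc1cc(OC)cc(OC)c1C(=O)O | intermediate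
16 | 2-[(9R)-9-(tert-butyldiphenylsilyloxy)dodecyl]-6-hydroxy-4-methoxybenzoic acid | CCC[C@@H](O[Si](c1ccccc1)(c1ccccc1)C(C)(C)C)CCCCCCCCc1cc(OC)cc(O)c1C(=O)O | intermediate
17 | 1,3-bis(triisopropylsilyloxy)benzene | CC(C)[Si](Oc1cccc(O[Si](C(C)C)(C(C)C)C(C)C)c1)(C(C)C)C(C)C | intermediate
18 | 2-[3,5-bis(triisopropylsilyloxy)phenyl]-4,4,5,5-tetramethyl-1,3,2-dioxaborolane | CC(C)[Si](Oc1cc(O[Si](C(C)C)(C(C)C)C(C)C)cc(B2OC(C)(C)C(C)(C)O2)c1)(C(C)C)C(C)C | intermediate (not isolated)
19 | 3,5-bis(triisopropylsilyloxy)phenol | CC(C)[Si](Oc1cc(O)cc(O[Si](C(C)C)(C(C)C)C(C)C)c1)(C(C)C)C(C)C | intermediate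
20 | 3,5-bis(triisopropylsilyloxy)phenyl trifluoromethanesulfonate | CC(C)[Si](Oc1cc(OS(=O)(=O)C(F)(F)F)cc(O[Si](C(C)C)(C(C)C)C(C)C)c1)(C(C)C)C(C)C | intermediate
21 | 6-bromohex-1-ene | C=CCCCCBr | starting material
22 | (S)-1,2-epoxypentane [(2S)-2-propyloxirane] | CCC[C@H]1CO1 | starting material
23 | hex-5-enylmagnesium bromide | C=CCCCC[Mg]Br | intermediate (not isolated)
24 | (S)-undec-10-en-4-ol | CCC[C@H](O)CCCCCC=C | intermediate
25 | 9-{(8S)-8-[(9-borabicyclo[3.3.1]nonan-9-yl)oxy]undecyl}-9-borabicyclo[3.3.1]nonane | CCC[C@H](OB1C2CCCC1CCC2)CCCCCCCB1C2CCCC1CCC2 | intermediate (not isolated)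
26 | (S)-11-[3,5-bis(triisopropylsilyloxy)phenyl]undecan-4-ol | CCC[C@H](O)CCCCCCCc1cc(O[Si](C(C)C)(C(C)C)C(C)C)cc(O[Si](C(C)C)(C(C)C)C(C)C)c1 | intermediate
27 | (R)-11-[3,5-bis(triisopropylsilyloxy)phenyl]undecan-4-yl 2-[(9R)-9-(tert-butyldiphenylsilyloxy)dodecyl]-6-hydroxy-4-methoxybenzoate | CCC[C@@H](O[Si](c1ccccc1)(c1ccccc1)C(C)(C)C)CCCCCCCCc1cc(OC)cc(O)c1C(=O)O[C@H](CCC)CCCCCCCc1cc(O[Si](C(C)C)(C(C)C)C(C)C)cc(O[Si](C(C)C)(C(C)C)C(C)C)c1 | intermediate
28 | 5'-methoxy-integracin B: (R)-11-(3,5-dihydroxyphenyl)undecan-4-yl 2-hydroxy-6-[(9R)-9-hydroxydodecyl]-4-methoxybenzoate | CCC[C@@H](O)CCCCCCCCc1cc(OC)cc(O)c1C(=O)O[C@H](CCC)CCCCCCCc1cc(O)cc(O)c1 | target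

## Step count and risks

Total step count: 16.
Longest linear sequence: 9 steps (1, 2, 3, 6, 7, 8, 9, 15, 16); the other branches are 4–5–6–…, 10–11–12–14–… and 13–14–….

Steps most likely to fail:

**Step 9** (BCl3 mono-demethylation of the free acid next to a silyl ether; risks are desilylation, double demethylation or decarboxylation). Fallback: set out from bromide 13. Exchange with n-BuLi at −78 °C as before (aryllithium 14) but quench with DMF to obtain the aldehyde 2-[(9R)-9-(tert-butyldiphenylsilyloxy)dodecyl]-4,6-dimethoxybenzaldehyde F1. MgI2·OEt2 in toluene/Et2O at 50 °C cleaves only the methyl ether chelated to the formyl group and gives the salicylaldehyde 2-[(9R)-9-(tert-butyldiphenylsilyloxy)dodecyl]-6-hydroxy-4-methoxybenzaldehyde F2. Pinnick oxidation (NaClO2, NaH2PO4, 2-methylbut-2-ene, t-BuOH/H2O) then comes back to the route at acid 16.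

**Step 14** (B-alkyl coupling of an electron-rich, silyl-protected triflate with a borane carrying a free hydroxyl; risks are slow alkyl transfer, triflate hydrolysis, β-hydride elimination). Fallback: set out from triflate 20. Couple it with vinylboronic acid pinacol ester (PdCl2(dppf), K3PO4·H2O, THF, 65 °C) to the styrene 3,5-bis(triisopropylsilyloxy)styrene F3. Olefin cross-metathesis of F3 with an excess of alkenol 24 (second-generation Grubbs catalyst, RuCl2(=CHPh)(H2IMes)(PCy3), CH2Cl2, 40 °C) gives (S,E)-11-[3,5-bis(triisopropylsilyloxy)phenyl]undec-10-en-4-ol F4. Hydrogenation (H2, Pd/C, EtOAc, rt) of the styrene double bond comes back to the route at alcohol 26; the stereocenter is never involved.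

**Step 15** (Mitsunobu union of a di-ortho-substituted salicylic acid with a secondary alcohol; risks are elimination of the alcohol, phenol alkylation, poor conversion). Fallback: set out from alcohol 26 and acid 16. Treat 26 with MsCl/Et3N in CH2Cl2 at 0 °C to give the mesylate (S)-11-[3,5-bis(triisopropylsilyloxy)phenyl]undecan-4-yl methanesulfonate F5, with configuration retained because only the O–S bond is formed. Convert 16 with Cs2CO3 (0.5 equiv) in DMF into the cesium carboxylate cesium 2-[(9R)-9-(tert-butyldiphenylsilyloxy)dodecyl]-6-hydroxy-4-methoxybenzoate F6. F6 displaces the mesylate of F5 at 50 °C by SN2 with inversion and comes back to the route at ester 27.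

## Further compounds

F1 | step 9 | 2-[(9R)-9-(tert-butyldiphenylsilyloxy)dodecyl]-4,6-dimethoxybenzaldehyde | CCC[C@@H](O[Si](c1ccccc1)(c1ccccc1)C(C)(C)C)CCCCCCCCc1cc(OC)cc(OC)c1C=O
F2 | step 9 | 2-[(9R)-9-(tert-butyldiphenylsilyloxy)dodecyl]-6-hydroxy-4-methoxybenzaldehyde | CCC[C@@H](O[Si](c1ccccc1)(c1ccccc1)C(C)(C)C)CCCCCCCCc1cc(OC)cc(O)c1C=O
F3 | step 14 | 3,5-bis(triisopropylsilyloxy)styrene | C=Cc1cc(O[Si](C(C)C)(C(C)C)C(C)C)cc(O[Si](C(C)C)(C(C)C)C(C)C)c1
F4 | step 14 | (S,E)-11-[3,5-bis(triisopropylsilyloxy)phenyl]undec-10-en-4-ol | CCC[C@H](O)CCCCC/C=C/c1cc(O[Si](C(C)C)(C(C)C)C(C)C)cc(O[Si](C(C)C)(C(C)C)C(C)C)c1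
F5 | step 15 | (S)-11-[3,5-bis(triisopropylsilyloxy)phenyl]undecan-4-yl methanesulfonate | CCC[C@H](OS(C)(=O)=O)CCCCCCCc1cc(O[Si](C(C)C)(C(C)C)C(C)C)cc(O[Si](C(C)C)(C(C)C)C(C)C)c1
F6 | step 15 | cesium 2-[(9R)-9-(tert-butyldiphenylsilyloxy)dodecyl]-6-hydroxy-4-methoxybenzoate | CCC[C@@H](O[Si](c1ccccc1)(c1ccccc1)C(C)(C)C)CCCCCCCCc1cc(OC)cc(O)c1C(=O)[O-].[Cs+]
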